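**Strategy.** Ring B of crotobarin (C5–C10, atisane numbering) is cut at C7–C8 and C5–C10. This exploits the fact that C9 is a latent ketone flanked by two enolisable carbons, C8 and C10, so C8–C9(=O)–C10 acts as a 1,3-bis-nucleophile towards an allylic C5–C6–C7 bis-electrophile. The precursor is an ethyl ketone carrying a 2,6-dimethoxycyclohexa-2,5-dienyl group, a masked and still symmetric cyclohexane-1,3-dione that later becomes the bicyclo[2.2.2]octane. In one pot C8 is alkylated by a bromo allyl carbonate, then the C10 enolate closes the spiro ring in a Pd2(dba)3/chiral-diphosphine allylic alkylation that creates the C5 isopropenyl stereocentre. Michael addition, iodolactonisation and a radical bicyclisation complete the skeleton.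

Key step: step 4

Remark: atisane numbering is used throughout (C5 isopropenyl carbon, C8 quaternary bridgehead, C9 lactone-oxygen carbon, C10 methyl-bearing carbon, C11 its CH2 neighbour on C9, C14 acetoxy carbon, C15 ketone, C16=C17 exocyclic alkene). Compounds 1 and 4 are taken as commercial; 4 is otherwise the Birch product of 1,3-dimethoxybenzene.

Step 1
Reactants: 1 5-bromo-2-methylpent-2-ene
Product: 2 (E)-5-bromo-2-methylpent-2-en-1-ol
Conditions: SeO2 (0.3 equiv), t-BuOOH, salicylic acid (cat.), CH2Cl2, rt
Reagents that add atoms: tert-butyl hydroperoxide, CC(C)(C)OO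
Why: Selenium dioxide allylic oxidation (ene reaction, then [2,3]-sigmatropic shift) of a gem-dimethyl alkene should hydroxylate the (E)-methyl group selectively and leave the primary bromide alone.

Step 2
Reactants: 2 (E)-5-bromo-2-methylpent-2-en-1-ol
Product: 3 tert-butyl (E)-5-bromo-2-methylpent-2-en-1-yl carbonate
Conditions: Boc2O, DMAP (cat.), MeCN, rt
Reagents that add atoms: di-tert-butyl dicarbonate, CC(C)(C)OC(=O)OC(=O)OC(C)(C)C
Why: O-acylation gives an allylic tert-butyl carbonate that zerovalent palladium can ionise but that is too hindered to acylate an enolate.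

Step 3
Reactants: 4 1,5-dimethoxycyclohexa-1,4-diene; 5 N-methoxy-N-methylpropanamide
Product: 6 1-(2,6-dimethoxycyclohexa-2,5-dien-1-yl)propan-1-one
Conditions: t-BuLi (1.05 equiv), THF/HMPA, −78 °C; then 5, −78 °C; H2O
Reagents that add atoms: none
Why: The doubly allylic CH2 between the two methoxy-bearing carbons is lithiated selectively, and the Weinreb ketone synthesis stops at the ketone because the chelated tetrahedral adduct survives until the quench.

Step 4
Reactants: 6 1-(2,6-dimethoxycyclohexa-2,5-dien-1-yl)propan-1-one; 3 tert-butyl (E)-5-bromo-2-methylpent-2-en-1-yl carbonate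
Product: 8 1,5-dimethoxy-8-methyl-9-(prop-1-en-2-yl)spiro[5.5]undeca-1,4-dien-7-one (ring B ketone spiro-fused at C8; C5 configured as in crotobarin, C10 methyl trans to isopropenyl), via C8-alkylated ketone carbonate 7 (not isolated)
Conditions: KN(SiMe3)2 (1.0 equiv), THF, −78 to 0 °C; 3, NaI (cat.), 0 °C to rt; then LiN(SiMe3)2 (1.2 equiv), −78 °C; Pd2(dba)3·CHCl3 (2.5 mol %), trans-N,N′-bis(2-diphenylphosphinobenzoyl)cyclohexane-1,2-diamine (7.5 mol %), −78 °C to rt; H2O
Reagents that add atoms: none
Why: The thermodynamic potassium enolate of 6 (C8–H is doubly allylic and α to the ketone, hence the most acidic site) is C-alkylated at C8 by the primary bromide of 3, as are the enolates of Birch reductive alkylations, which forms C7–C8 and leaves C10 as the only enolisable position of 7. The lithium enolate at C10 then attacks the η3-allyl complex of divalent palladium formed by ionisation of the tert-butyl carbonate (Tsuji–Trost allylic alkylation of a preformed ketone enolate), which forms C5–C10. Ring B closes in the 6-exo mode at the substituted allyl terminus C5, since attack at C18 would need an eight-membered ring, and the 2-methylallyl unit emerges directly as the isopropenyl group. C5 is the only lasting new stereocentre: the chiral diphosphine selects one face of the allyl complex while the two faces interconvert by η3–η1–η3 isomerisation at the CH2 terminus, and the ligand antipode is to be chosen for the C5 configuration drawn; C10 is epimerisable (trans expected) and is reset in step 5; C8 is not stereogenic because the dimethoxycyclohexadiene ring is symmetric. The step needs C- over O-allylation, which the soft allyl electrophile favours, and a clean order of events, which is secured by adding Pd2(dba)3 only after the first alkylation.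

Step 5
Reactants: 8 spiro ketone; 9 methyl acrylate
Product: 11 3-[1,5-dimethoxy-8-methyl-7-oxo-9-(prop-1-en-2-yl)spiro[5.5]undeca-1,4-dien-8-yl]propanoic acid (C5 and C10 as in crotobarin; propanoic chain trans to isopropenyl), via methyl ester 10 (not isolated)
Conditions: 9 (1.5 equiv), KOtBu (0.2 equiv), t-BuOH/THF, 0 °C to rt; then LiOH, THF/MeOH/H2O, rt; 1 M HCl to pH 5, 0 °C
Reagents that add atoms: lithium hydroxide, [Li+].[OH-]
Why: Base-catalysed Michael addition of the C10 enolate (the only enolisable position) should occur anti to the adjacent C5 isopropenyl group, which allylic strain with the enolate methyl holds pseudo-axial, so the quaternary C10 centre forms with the chain trans to isopropenyl; the ester is then saponified.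

Step 6
Reactants: 11 keto acid
Product: 13 3-[2-methyl-1-methylidene-7,11-dioxo-3-(prop-1-en-2-yl)spiro[5.5]undecan-2-yl]propanoic acid (C5, C10 as in crotobarin), via bis(enol ether) alkene acid 12 (not isolated)
Conditions: Ph3PCH3Br (6 equiv), KOtBu (6 equiv), toluene, 100 °C; then 1 M HCl, THF, rt
Reagents that add atoms: methyltriphenylphosphonium bromide, C[P+](c1ccccc1)(c1ccccc1)c1ccccc1.[Br-]; water, O
Why: Wittig methylenation with excess lithium-free ylide at high temperature, the protocol for ketones flanked by quaternary carbons, should convert the non-enolisable C9 ketone into the exocyclic alkene (the carboxylate is inert), and dilute acid then hydrolyses both methyl enol ethers to the 2,2-disubstituted cyclohexane-1,3-dione.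

Step 7
Reactants: 13 spiro dione alkene acid
Product: 14 iodolactone (cis-fused δ-lactone on ring B; C9 carries the lactone oxygen and an iodomethyl group; C5, C9, C10 as in crotobarin)
Conditions: I2 (3 equiv), NaHCO3, MeCN/H2O, 0 °C, dark
Reagents that add atoms: iodine, II
Why: Iodolactonisation: the carboxylate opens the iodonium ion of the C9=C11 alkene at the more substituted carbon C9 in a 6-exo closure along the axial trajectory from the side of its own C10 tether, which gives the cis-fused δ-lactone with the target C9 configuration and an equatorial iodomethyl group, while the isopropenyl group has no nucleophile within reach.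

Step 8
Reactants: 14 iodolactone
Product: 16 iodolactone enedione (cyclohex-4-ene-1,3-dione ring, in equilibrium with its vinylogous-acid enol tautomers), via bis(trimethylsilyl enol ether) 15 (not isolated)
Conditions: Me3SiOTf (2.5 equiv), Et3N (3 equiv), CH2Cl2, 0 °C; then Pd(OAc)2 (1.1 equiv), MeCN, rt; aq. NaHCO3
Reagents that add atoms: none
Why: Saegusa–Ito oxidation: one silyl enol ether of 15 is transferred to Pd(OAc)2 and β-hydride elimination gives the enone; which of the two equivalent ketones is desaturated does not matter, because both enediones are tautomers of one vinylogous acid and converge in step 9.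

Step 9
Reactants: 16 iodolactone enedione
Product: 17 crotobarin lacking the C17 methylene and carrying a ketone at C14 (bicyclo[2.2.2]octane-14,15-dione lactone)
Conditions: Bu3SnH (1.3 equiv, slow addition), AIBN (0.2 equiv), benzene, 80 °C
Reagents that add atoms: none
Why: Giese-type radical cyclisation: the primary C11 radical adds to C12, the β-carbon of the enone (6-exo-trig, polarity-matched), which closes the bicyclo[2.2.2]octane with the bridgeheads C8 and C12 fixed by the tether, and Bu3SnH quenches the α-keto radical.

Step 10
Reactants: 17 bicyclic diketone lactone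
Product: 18 C15 ethylene ketal of 17 (C14 ketone free)
Conditions: Me3SiOCH2CH2OSiMe3 (3 equiv), Me3SiOTf (0.1 equiv), CH2Cl2, −78 to −20 °C; pyridine quench
Reagents that add atoms: 1,2-bis(trimethylsilyloxy)ethane, C[Si](C)(C)OCCO[Si](C)(C)C
Why: Silyl triflate-catalysed ketalisation should select C15, because a tetrahedral ketal carbon at C14 would force one oxygen against the axial C20 methyl group (C14 and C20 are 1,3-diaxial on ring B), which lies over the cleft between the C9–C11 and C14–C13 bridges.

Step 11
Reactants: 18 keto ketal
Product: 19 C14 alcohol (hydroxyl pointing towards the C15 bridge, as in crotobarin), C15 ketal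
Conditions: SmI2 (4 equiv), HMPA, t-BuOH (2 equiv), THF, 0 °C
Reagents that add atoms: none
Why: Electron-transfer ketone reduction of the dissolving-metal type: the oxido-samarium carbanion should place its bulky O–Sm(HMPA) group in the open cleft towards C15 and be protonated on the C20 side, which gives the thermodynamically preferred C14 alcohol and leaves lactone, ketal and alkenes untouched.

Step 12
Reactants: 19 hydroxy ketal
Product: 21 crotobarin lacking the C17 methylene (C16 = CH2), via acetoxy ketal 20 (not isolated)
Conditions: Ac2O, DMAP, pyridine, rt; then 2 M HCl, THF, rt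
Reagents that add atoms: acetic anhydride, CC(=O)OC(C)=O; water, O
Why: DMAP-catalysed acetylation of the exposed C14 hydroxyl, then mild acid hydrolysis of the dioxolane, frees the C15 ketone; the β-acetoxy ketone cannot eliminate because C8 is quaternary.

Step 13
Reactants: 21 keto acetate
Product: 22 crotobarin
Conditions: (CH2O)n, N-methylanilinium trifluoroacetate, THF, 65 °C
Reagents that add atoms: formaldehyde (as paraformaldehyde), C=O
Why: Mannich condensation–elimination (α-methylenation) at C16, the only enolisable position of the C15 ketone since C8 is quaternary, installs the exocyclic enone.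

**Compound list**

1 | 5-bromo-2-methylpent-2-ene | CC(C)=CCCBr | starting material
2 | (E)-5-bromo-2-methylpent-2-en-1-ol | OC/C(C)=C/CCBr | intermediate
3 | tert-butyl (E)-5-bromo-2-methylpent-2-en-1-yl carbonate | CC(C)(C)OC(=O)OC/C(C)=C/CCBr | intermediate
4 | 1,5-dimethoxycyclohexa-1,4-diene | COC1=CCC=C(OC)C1 | starting material
5 | N-methoxy-N-methylpropanamide | CCC(=O)N(C)OC | starting material
6 | 1-(2,6-dimethoxycyclohexa-2,5-dien-1-yl)propan-1-one | CCC(=O)C1C(OC)=CCC=C1OC | intermediate
7 | tert-butyl (E)-5-(2,6-dimethoxy-1-propanoylcyclohexa-2,5-dien-1-yl)-2-methylpent-2-en-1-yl carbonate | CCC(=O)C1(CC/C=C(\C)COC(=O)OC(C)(C)C)C(OC)=CCC=C1OC | intermediate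
8 | 1,5-dimethoxy-8-methyl-9-(prop-1-en-2-yl)spiro[5.5]undeca-1,4-dien-7-one, C5 as in crotobarin, methyl trans to isopropenyl | CC(=C)[C@@H]1CCC2(C(OC)=CCC=C2OC)C(=O)[C@H]1C | intermediate
9 | methyl acrylate | C=CC(=O)OC | starting material
10 | methyl 3-[1,5-dimethoxy-8-methyl-7-oxo-9-(prop-1-en-2-yl)spiro[5.5]undeca-1,4-dien-8-yl]propanoate, chain trans to isopropenyl | CC(=C)[C@@H]1CCC2(C(OC)=CCC=C2OC)C(=O)[C@@]1(C)CCC(=O)OC | intermediate
11 | 3-[1,5-dimethoxy-8-methyl-7-oxo-9-(prop-1-en-2-yl)spiro[5.5]undeca-1,4-dien-8-yl]propanoic acid, chain trans to isopropenyl | CC(=C)[C@@H]1CCC2(C(OC)=CCC=C2OC)C(=O)[C@@]1(C)CCC(=O)O | intermediate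
12 | 3-[1,5-dimethoxy-8-methyl-7-methylidene-9-(prop-1-en-2-yl)spiro[5.5]undeca-1,4-dien-8-yl]propanoic acid | CC(=C)[C@@H]1CCC2(C(OC)=CCC=C2OC)C(=C)[C@@]1(C)CCC(=O)O | intermediate
13 | 3-[2-methyl-1-methylidene-7,11-dioxo-3-(prop-1-en-2-yl)spiro[5.5]undecan-2-yl]propanoic acid | CC(=C)[C@@H]1CCC2(C(=O)CCCC2=O)C(=C)[C@@]1(C)CCC(=O)O | intermediate
14 | iodolactone: spiro cyclohexane-1,3-dione with cis-fused δ-lactone, iodomethyl and lactone oxygen on C9 | CC(=C)[C@@H]1CCC2(C(=O)CCCC2=O)[C@@]3(CI)OC(=O)CC[C@@]13C | intermediate
15 | bis(trimethylsilyl enol ether) of 14 | CC(=C)[C@@H]1CCC2(C(O[Si](C)(C)C)=CCC=C2O[Si](C)(C)C)[C@@]3(CI)OC(=O)CC[C@@]13C | intermediate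
16 | iodolactone enedione, one tautomer drawn; the spiro carbon is left undefined because the tautomers interconvert | CC(=C)[C@@H]1CCC2(C(=O)C=CCC2=O)[C@@]3(CI)OC(=O)CC[C@@]13C | intermediate
17 | crotobarin lacking the C17 methylene, with a ketone at C14 (14,15-diketone) | C1C(=O)[C@]23CC[C@@H](C(=C)C)[C@]4(C)CCC(=O)O[C@@]42C[C@H]1CC3=O | intermediate
18 | C15 ethylene ketal of 17 | C1C5(OCCO5)[C@]23CC[C@@H](C(=C)C)[C@]4(C)CCC(=O)O[C@@]42C[C@H]1CC3=O | intermediate
19 | C14 alcohol (crotobarin configuration), C15 ethylene ketal | C1C5(OCCO5)[C@]23CC[C@@H](C(=C)C)[C@]4(C)CCC(=O)O[C@@]42C[C@H]1C[C@@H]3O | intermediate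
20 | C14 acetate, C15 ethylene ketal | C1C5(OCCO5)[C@]23CC[C@@H](C(=C)C)[C@]4(C)CCC(=O)O[C@@]42C[C@H]1C[C@@H]3OC(C)=O | intermediate
21 | crotobarin lacking the C17 methylene (C16 = CH2) | C1C(=O)[C@]23CC[C@@H](C(=C)C)[C@]4(C)CCC(=O)O[C@@]42C[C@H]1C[C@@H]3OC(C)=O | intermediate
22 | crotobarin | C=C1C(=O)[C@]23CC[C@@H](C(=C)C)[C@]4(C)CCC(=O)O[C@@]42C[C@H]1C[C@@H]3OC(C)=O | target

**Step count.** Total: 13 steps. Longest linear sequence: 12 steps (steps 1, 2, 4 to 13).

**Steps most likely to fail**

Step 4. The closure may lose enantiofacial control at the allyl terminus, or the hindered enolate may be allylated on oxygen. The fallback replaces the catalytic asymmetric closure by a stereospecific double displacement. It sets out from 6: the potassium enolate of 6 opens the enantioenriched cyclic sulfate (R)-4-(prop-1-en-2-yl)-1,3,2-dioxathiane 2,2-dioxide F1 (made from the corresponding (R)-1,3-diol) at its primary carbon, giving the potassium alkyl sulfate F2. LiN(SiMe3)2 then forms the C10 enolate, which displaces the secondary allylic sulfate with inversion and closes ring B. The sequence comes back to the route at 8.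

Step 6. Ylide addition to a carbonyl flanked by two quaternary carbons may be too slow, so the ketone may not be converted. The fallback is a Peterson olefination with a smaller nucleophile, setting out from 11: Me3SiCH2Li with CeCl3 adds to the lithium salt of 11 to give the β-hydroxysilane F3 (either C9 epimer serves). The aqueous HCl treatment already planned then brings about elimination of trimethylsilanol and hydrolysis of the enol ethers, so the sequence comes back at 13.

Step 11. Hydrogen may be delivered to C14 from the open cleft, giving the epimeric alcohol, or electron transfer to the hindered ketone may be sluggish. The fallback separates reduction from stereocontrol, setting out from 18: LiAlH(OtBu)3 reduces the ketone to an alcohol that should be rich in the C14 epimer F4. Meerwein–Ponndorf–Verley/Oppenauer equilibration with Al(OiPr)3 in i-PrOH containing a little acetone then shuttles F4 through 18 to the thermodynamically favoured alcohol, so the sequence comes back at 19.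

Further compounds
F1 | step 4 | (R)-4-(prop-1-en-2-yl)-1,3,2-dioxathiane 2,2-dioxide | CC(=C)[C@H]1CCOS(=O)(=O)O1
F2 | step 4 | potassium (R)-5-(2,6-dimethoxy-1-propanoylcyclohexa-2,5-dien-1-yl)-2-methylpent-1-en-3-yl sulfate | CCC(=O)C1(CC[C@@H](OS(=O)(=O)[O-])C(=C)C)C(OC)=CCC=C1OC.[K+]
F3 | step 6 | 3-[7-hydroxy-1,5-dimethoxy-8-methyl-9-(prop-1-en-2-yl)-7-(trimethylsilylmethyl)spiro[5.5]undeca-1,4-dien-8-yl]propanoic acid (C9 epimer not defined) | CC(=C)[C@@H]1CCC2(C(OC)=CCC=C2OC)C(O)(C[Si](C)(C)C)[C@@]1(C)CCC(=O)O
F4 | step 11 | C14 epimer of 19 | C1C5(OCCO5)[C@]23CC[C@@H](C(=C)C)[C@]4(C)CCC(=O)O[C@@]42C[C@H]1C[C@H]3O
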